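A direct plan would take both end groups from one common C15 enyne A1 (ring B type, O3 as tert-butyl carbonate, made by Sonogashira coupling of a cyclohexenyl triflate).
For ring A, the C5=C6 bond of A1 would be epoxidised with a peracid to the anti-epoxide A2, the carbonate would open A2 at C5 under BF3 to the bridged cyclic carbonate A3, and hydride, fluoride and MnO2 would give the C15 trihydroxy aldehyde A4.
A1 would also be carried through five further steps to the C25 Wittig salt A5, and a last Wittig reaction of A5 with A4 would give the target.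
Weak step (i), the peracid epoxidation A1 → A2: C5 and C6 would be set together with only a remote carbonate to tell the faces apart, on the more hindered of two olefins, and the minor epoxide would be discarded.
Weak step (ii), the Lewis acid opening A2 → A3: it has no precedent on a fully substituted propargylic epoxide, and it would have to close a bridged 2,4-dioxabicyclo[3.3.1]nonanone through the chair with O3 axial against an axial C1 methyl, in competition with ionisation at C6.
Weak step (iii), the end game: a Wittig reaction on the unprotected triol aldehyde A4 would give an 11Z/11E mixture to be corrected by heating the finished polyene, after a run of carbonate, silyl, hydride and oxidation steps that build nothing.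

**Retrosynthetic overview**
C9 + C22 + C9: the chain C7–C7' is made first as one symmetrical C22 heptaenediyne without stereocentres; its two terminal alkynes become the C7'≡C8' triple bond and, after reduction, the C7=C8 double bond.
Ring B enters as an enol triflate (Sonogashira, C6'–C7'). Ring A enters last, as a C9 α-hydroxy ketone: the C31 lithium acetylide adds to its C6 carbonyl, which forms C6–C7 and sets C6 from C5.
The two triple bonds are then told apart by the C6 hydroxyl, since hydride is delivered only to the propargylic one.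
Ring A takes its oxygens from ketoisophorone: C3 by transfer hydrogenation, O5 by a hydroxyl-directed enone epoxidation that hydride opens at C4, each under direct 1,2- or 1,3-control.
No ring is closed, no tetrasubstituted olefin is epoxidised, no bridged carbonate is needed, the E/Z question is settled on the C22 hydrocarbon, and the end game uses no Wittig step, acid or heat.

Key step: step 11

Remark: carotenoid numbering is used for all ring and chain atoms (ring A C1–C6, chain C7–C15, primed numbers for the ring B half); the sense of induction of the catalyst in step 1 is assigned by analogy with aryl ketones.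

Step 1
Reactants: 1 ketoisophorone, 2,6,6-trimethylcyclohex-2-ene-1,4-dione
Product: 2 (S)-phorenol, (4S)-4-hydroxy-2,6,6-trimethylcyclohex-2-en-1-one
Conditions: RuCl(p-cymene)[(S,S)-TsDPEN] (0.5 mol%), iPrOH, rt
Reagents that add atoms: none
Why: Asymmetric transfer hydrogenation (Noyori–Ikariya) with the chiral divalent ruthenium hydride should reduce only the C3 carbonyl, because the C6 carbonyl lies between two fully substituted carbons, and should set C3 as S under catalyst control, the enone π system taking the place of the aryl group of the usual model.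

Step 2
Reactants: 2 (S)-phorenol
Product: 3 cis-epoxy alcohol, (1S,5S,6S)-5-hydroxy-1,3,3-trimethyl-7-oxabicyclo[4.1.0]heptan-2-one
Conditions: t-BuOOH (1.5 equiv), benzyltrimethylammonium hydroxide (0.1 equiv), THF, −10 → 0 °C
Reagents that add atoms: tert-butyl hydroperoxide, CC(C)(C)OO
Why: In this nucleophilic (Weitz–Scheffer) epoxidation of a γ-hydroxy enone in an aprotic solvent, the free C3 hydroxyl should hydrogen-bond the hydroperoxide anion and deliver it to C4 on its own face, which sets O5 cis to O3; catalytic base at low temperature is meant to outrun isomerisation of 2 to the 1,4-diketone.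

Step 3
Reactants: 3 cis-epoxy alcohol
Product: 4 silylated epoxy ketone, (1S,5S,6S)-5-(tert-butyldimethylsilyloxy)-1,3,3-trimethyl-7-oxabicyclo[4.1.0]heptan-2-one
Conditions: TBSCl (1.2 equiv), imidazole (2 equiv), DMF, rt
Reagents that add atoms: tert-butyldimethylsilyl chloride, TBSCl, CC(C)(C)[Si](C)(C)Cl
Why: Silylation of the only hydroxyl masks O3, so that after step 4 the C6 carbinol is the only secondary alcohol left; the epoxide and the non-enolisable ketone are not touched.

Step 4
Reactants: 4 silylated epoxy ketone
Product: 5 diol, (2S,4S)-4-(tert-butyldimethylsilyloxy)-2,6,6-trimethylcyclohexane-1,2-diol (either C1 epimer)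
Conditions: LiBHEt3 (3.5 equiv), THF, 0 → 60 °C; aq. NH4Cl
Reagents that add atoms: none
Why: LiBHEt3 reduces the ketone and then opens the trisubstituted epoxide by SN2 attack of hydride on C4, the only epoxide carbon that is not fully substituted (the usual regiochemistry for trisubstituted epoxides), so O5 stays on C5 with its configuration; the C6 alkoxide is held as its triethylborane complex, which should keep it from epoxide migration, and the C6 configuration is of no consequence.

Step 5
Reactants: 5 diol
Product: 6 ring A ketone, (2S,4S)-4-(tert-butyldimethylsilyloxy)-2-hydroxy-2,6,6-trimethylcyclohexan-1-one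
Conditions: IBX (2-iodoxybenzoic acid, 2.5 equiv), EtOAc, 75 °C
Reagents that add atoms: none
Why: The pentavalent iodine reagent oxidises the one secondary alcohol to the ketone and is known to take 1,2-diols to α-hydroxy ketones without C–C cleavage; the tertiary C5 hydroxyl and the silyl ether are inert, and this is the only reduction–oxidation pair of the route, placed at the C9 stage.

Step 6
Reactants: 7 actinol, (4R,6R)-4-hydroxy-2,2,6-trimethylcyclohexan-1-one
Product: 8 actinol silyl ether, (4R,6R)-4-(tert-butyldimethylsilyloxy)-2,2,6-trimethylcyclohexan-1-one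
Conditions: TBSCl (1.2 equiv), imidazole (2 equiv), DMF, rt
Reagents that add atoms: tert-butyldimethylsilyl chloride, TBSCl, CC(C)(C)[Si](C)(C)Cl
Why: Silylation of the only hydroxyl gives an ether that should survive the amide base, the coupling, the acetylide and the hydride of the later steps; both stereocentres are untouched.

Step 7
Reactants: 8 actinol silyl ether
Product: 10 ring B enol triflate, (4R)-4-(tert-butyldimethylsilyloxy)-2,6,6-trimethylcyclohex-1-en-1-yl trifluoromethanesulfonate, via lithium enolate 9 (not isolated)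
Conditions: LiN(iPr)2 (1.15 equiv), THF, −78 °C; PhNTf2, −78 → 0 °C; aq. NH4Cl
Reagents that add atoms: N-phenylbis(trifluoromethanesulfonimide), PhNTf2, O=S(=O)(N(c1ccccc1)S(=O)(=O)C(F)(F)F)C(F)(F)F
Why: Because C1' is quaternary the ketone enolises only towards C5', and O-sulfonylation of the lithium enolate (enol triflate formation) gives the single C5'=C6' triflate; the C5' stereocentre is given up and C3' is untouched.

Step 8
Reactants: 11 (E)-3-methylpent-2-en-4-yn-1-ol
Product: 12 C6 Wittig salt, [(2E)-3-methylpent-2-en-4-yn-1-yl]triphenylphosphonium bromide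
Conditions: PPh3·HBr (1.1 equiv), MeOH, rt; crystallisation
Reagents that add atoms: triphenylphosphine hydrobromide, [Br-].c1ccc(cc1)[PH+](c1ccccc1)c1ccccc1
Why: PPh3·HBr converts the primary allylic alcohol into the allylic phosphonium salt (the standard preparation of isoprenoid Wittig salts); the terminal alkyne is not affected, and any 2Z salt formed through the allylic cation is removed by crystallisation.

Step 9
Reactants: 12 C6 Wittig salt; 13 (2E,4E,6E)-2,7-dimethylocta-2,4,6-trienedial
Product: 16 C22 heptaenediyne, (3E,5E,7E,9E,11E,13E,15E)-3,7,12,16-tetramethyloctadeca-3,5,7,9,11,13,15-heptaene-1,17-diyne, via C6 ylide 14 (not isolated), via C16 enynal 15 (not isolated)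
Conditions: 12 (2.2 equiv), NaOMe (2.3 equiv), MeOH/CH2Cl2, 0 °C → rt; then heptane, 80 °C, crystallisation
Reagents that add atoms: none
Why: A twofold Wittig olefination of the symmetrical dialdehyde forms C11=C12 and C11'=C12'; the hindered 11Z and 11'Z isomers are brought to E by heating a hydrocarbon that has no stereocentre or hydroxyl, the all-E diyne is purified by crystallisation, and methoxide is too weak a base to touch the terminal alkynes.

Step 10
Reactants: 10 ring B enol triflate; 16 C22 heptaenediyne
Product: 17 ring B C31 polyenediyne, tert-butyldimethyl{[(1R)-3,5,5-trimethyl-4-[(3E,5E,7E,9E,11E,13E,15E)-3,7,12,16-tetramethyloctadeca-3,5,7,9,11,13,15-heptaene-1,17-diyn-1-yl]cyclohex-3-en-1-yl]oxy}silane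
Conditions: Pd(PPh3)4 (5 mol%), CuI (10 mol%), iPr2NH, DMF (degassed), rt → 45 °C, dark; 16 in excess (3 equiv), recovered
Reagents that add atoms: none
Why: Sonogashira coupling of the hindered cyclohexenyl triflate with one of the two equivalent terminal alkynes forms C6'–C7'; the excess of diyne keeps double coupling low, exclusion of oxygen suppresses oxidative alkyne dimerisation, and zerovalent palladium leaves the polyene geometry and C3' alone.

Step 11
Reactants: 17 ring B C31 polyenediyne; 6 ring A ketone
Product: 20 C40 diynediol, (3S,5S,6R,3'R)-3,3'-bis(tert-butyldimethylsilyloxy)-7,8,7',8'-tetradehydro-5,6-dihydro-β,β-carotene-5,6-diol, via lithium acetylide 18 (not isolated), via lithium alkoxide 19 (not isolated)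
Conditions: 17, LiN(iPr)2 (1.05 equiv), THF, −78 °C; 6 (1.5 equiv), LiN(iPr)2 (1.5 equiv), THF, −78 °C; combined, −78 °C → rt, dark; aq. NH4Cl
Reagents that add atoms: none
Why: The lithium acetylide of the C31 polyenediyne adds to the C6 carbonyl of the lithium alkoxide of 6 (1,2-addition), which forms the C6–C7 bond and completes the C40 skeleton. The closest known reaction types are the chelation-controlled addition of metal acetylides to cyclic α-hydroxy ketones and the acetylide additions to 2,2,6-trimethylcyclohexanones used for ionone- and abscisic acid-type side chains. No ring is closed. The one new stereocentre, C6, is controlled by C5 and the ring: with O3 and O5 equatorial (O5–Li chelated to the carbonyl oxygen), the C5 methyl and one C1 methyl are both axial on the lower face, so the acetylide should add axially from the upper face, cis to O5 and O3, placing the new hydroxyl trans to O5 as in the target. The step needs addition to a ketone flanked by two fully substituted carbons: the linear acetylide is the smallest carbon nucleophile, the ketone cannot enolise so no proton transfer competes, and the C9 ketone is used in excess.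

Step 12
Reactants: 20 C40 diynediol
Product: 21 bis-silyl ether of the target, (3S,5S,6S,3'R)-3,3'-bis(tert-butyldimethylsilyloxy)-7',8'-didehydro-5,6-dihydro-β,β-carotene-5,6-diol
Conditions: NaAlH2(OCH2CH2OCH3)2 (Red-Al, 5 equiv), THF/toluene, 0 °C → rt, dark; aq. potassium sodium tartrate
Reagents that add atoms: none
Why: The C6 alkoxide binds aluminium and delivers hydride to C7 (trans-hydroalumination of a propargylic alcohol), so protonolysis of the C8–Al bond leaves the 7E alkene; the 7',8' triple bond has no propargylic hydroxyl and should stay, as should the polyene, the silyl ethers and all stereocentres.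

Step 13
Reactants: 21 bis-silyl ether of the target
Product: 22 target, all-E (3S,5S,6S,3'R)-7',8'-didehydro-5,6-dihydro-β,β-carotene-3,5,6,3'-tetrol
Conditions: Bu4NF (3 equiv), THF, 0 °C → rt, dark
Reagents that add atoms: none
Why: Fluoride cleaves both secondary silyl ethers (desilylation) under non-acidic conditions, which spare the tertiary allylic C6 alcohol and the polyene; every stereocentre and double bond is already in place.

**Compound list**

1 | ketoisophorone, 2,6,6-trimethylcyclohex-2-ene-1,4-dione | CC1=CC(=O)CC(C)(C)C1=O | starting material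
2 | (S)-phorenol, (4S)-4-hydroxy-2,6,6-trimethylcyclohex-2-en-1-one | O=C1C(C)(C)C[C@H](O)C=C1C | intermediate
3 | cis-epoxy alcohol, (1S,5S,6S)-5-hydroxy-1,3,3-trimethyl-7-oxabicyclo[4.1.0]heptan-2-one | O=C1C(C)(C)C[C@H](O)[C@@H]2O[C@]12C | intermediate
4 | silylated epoxy ketone, (1S,5S,6S)-5-(tert-butyldimethylsilyloxy)-1,3,3-trimethyl-7-oxabicyclo[4.1.0]heptan-2-one | O=C1C(C)(C)C[C@H](O[Si](C)(C)C(C)(C)C)[C@@H]2O[C@]12C | intermediate
5 | diol, (2S,4S)-4-(tert-butyldimethylsilyloxy)-2,6,6-trimethylcyclohexane-1,2-diol (either C1 epimer) | OC1C(C)(C)C[C@H](O[Si](C)(C)C(C)(C)C)C[C@]1(C)O | intermediate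
6 | ring A ketone, (2S,4S)-4-(tert-butyldimethylsilyloxy)-2-hydroxy-2,6,6-trimethylcyclohexan-1-one | O=C1C(C)(C)C[C@H](O[Si](C)(C)C(C)(C)C)C[C@]1(C)O | intermediate
7 | actinol, (4R,6R)-4-hydroxy-2,2,6-trimethylcyclohexan-1-one | O=C1C(C)(C)C[C@H](O)C[C@H]1C | starting material
8 | actinol silyl ether, (4R,6R)-4-(tert-butyldimethylsilyloxy)-2,2,6-trimethylcyclohexan-1-one | O=C1C(C)(C)C[C@H](O[Si](C)(C)C(C)(C)C)C[C@H]1C | intermediate
9 | lithium enolate of 8 | CC1=C(O[Li])C(C)(C)C[C@H](O[Si](C)(C)C(C)(C)C)C1 | intermediate
10 | ring B enol triflate, (4R)-4-(tert-butyldimethylsilyloxy)-2,6,6-trimethylcyclohex-1-en-1-yl trifluoromethanesulfonate | CC1=C(OS(=O)(=O)C(F)(F)F)C(C)(C)C[C@H](O[Si](C)(C)C(C)(C)C)C1 | intermediate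
11 | (E)-3-methylpent-2-en-4-yn-1-ol | C#C/C(C)=C/CO | starting material
12 | C6 Wittig salt, [(2E)-3-methylpent-2-en-4-yn-1-yl]triphenylphosphonium bromide | C#C/C(C)=C/C[P+](c1ccccc1)(c1ccccc1)c1ccccc1.[Br-] | intermediate
13 | (2E,4E,6E)-2,7-dimethylocta-2,4,6-trienedial | O=C/C(C)=C/C=C/C=C(C)/C=O | starting material
14 | C6 ylide from 12 | C#C/C(C)=C/C=P(c1ccccc1)(c1ccccc1)c1ccccc1 | intermediate
15 | C16 enynal, (2E,4E,6E,8E,10E)-2,7,11-trimethyltrideca-2,4,6,8,10-pentaen-12-ynal | C#C/C(C)=C/C=C/C(C)=C/C=C/C=C(C)/C=O | intermediate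
16 | C22 heptaenediyne, (3E,5E,7E,9E,11E,13E,15E)-3,7,12,16-tetramethyloctadeca-3,5,7,9,11,13,15-heptaene-1,17-diyne | C#C/C(C)=C/C=C/C(C)=C/C=C/C=C(C)/C=C/C=C(C)/C#C | intermediate
17 | ring B C31 polyenediyne (3'R, O3' silyl ether, free terminal alkyne) | CC1=C(C#C/C(C)=C/C=C/C(C)=C/C=C/C=C(C)/C=C/C=C(C)/C#C)C(C)(C)C[C@H](O[Si](C)(C)C(C)(C)C)C1 | intermediate
18 | lithium acetylide of 17 | CC1=C(C#C/C(C)=C/C=C/C(C)=C/C=C/C=C(C)/C=C/C=C(C)/C#C[Li])C(C)(C)C[C@H](O[Si](C)(C)C(C)(C)C)C1 | intermediate
19 | lithium alkoxide of 6 | O=C1C(C)(C)C[C@H](O[Si](C)(C)C(C)(C)C)C[C@]1(C)O[Li] | intermediate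
20 | C40 diynediol, (3S,5S,6R,3'R)-3,3'-bis(tert-butyldimethylsilyloxy)-7,8,7',8'-tetradehydro-5,6-dihydro-β,β-carotene-5,6-diol | CC1=C(C#C/C(C)=C/C=C/C(C)=C/C=C/C=C(C)/C=C/C=C(C)/C#C[C@]2(O)C(C)(C)C[C@H](O[Si](C)(C)C(C)(C)C)C[C@]2(C)O)C(C)(C)C[C@H](O[Si](C)(C)C(C)(C)C)C1 | intermediate
21 | bis-silyl ether of the target, (3S,5S,6S,3'R)-3,3'-bis(tert-butyldimethylsilyloxy)-7',8'-didehydro-5,6-dihydro-β,β-carotene-5,6-diol | CC1=C(C#C/C(C)=C/C=C/C(C)=C/C=C/C=C(C)/C=C/C=C(C)/C=C/[C@]2(O)C(C)(C)C[C@H](O[Si](C)(C)C(C)(C)C)C[C@]2(C)O)C(C)(C)C[C@H](O[Si](C)(C)C(C)(C)C)C1 | intermediate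
22 | all-E (3S,5S,6S,3'R)-7',8'-didehydro-5,6-dihydro-β,β-carotene-3,5,6,3'-tetrol | CC1=C(C#C/C(C)=C/C=C/C(C)=C/C=C/C=C(C)/C=C/C=C(C)/C=C/[C@]2(O)C(C)(C)C[C@H](O)C[C@]2(C)O)C(C)(C)C[C@H](O)C1 | target

Total step count: 13. Longest linear sequence: 8 (steps 1–5, 11, 12, 13).

**Steps most likely to fail**

Step 11. The polyenyl lithium acetylide may add too slowly to a ketone that lies between two fully substituted carbons and carries an α-alkoxide, so that the C31 acetylide decays or the facial preference erodes on warming. The fallback reverses the order of grafting. It sets out from 6 and 16: the diyne 16 is used in excess (3 equiv), lithiated once with LiN(iPr)2 and added to the lithium alkoxide 19 of ketone 6, where the same axial attack should apply and the addition can be driven. This should give the ring A C31 diol with a free terminal alkyne, (1R,2S,4S)-4-(tert-butyldimethylsilyloxy)-2,6,6-trimethyl-1-[(3E,5E,7E,9E,11E,13E,15E)-3,7,12,16-tetramethyloctadeca-3,5,7,9,11,13,15-heptaene-1,17-diyn-1-yl]cyclohexane-1,2-diol F1. Sonogashira coupling of F1 with triflate 10 (Pd(PPh3)4, CuI, iPr2NH) then forms C6'–C7' as the last carbon–carbon bond and comes back to the route at 20.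

Step 4. The hydride opening may be slow, because C4 is reached only through the half-chair that has O3 pseudoaxial, and the C6 alkoxide formed first may migrate the epoxide (Payne rearrangement) before hydride arrives, which would give the wrong diol. The fallback puts oxygen on C5 of an enol ether instead of hydride on C4 of an epoxide. It sets out from actinol silyl ether 8: LiN(iPr)2 and Me3SiCl give the trimethylsilyl enol ether, tert-butyldimethyl{[(1R)-3,5,5-trimethyl-4-(trimethylsilyloxy)cyclohex-3-en-1-yl]oxy}silane F2. Rubottom oxidation of F2 (dimethyldioxirane, acetone, −40 °C; then citric acid, MeOH) gives the α-hydroxy ketone and comes back to the route at 6. The oxidant is expected to enter anti to the pseudoaxial C1 methyl, cis to O3; the C5 epimer, if formed, would be removed by chromatography.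

Step 10. Statistical double coupling, oxidative dimerisation of the terminal alkynes and poor solubility of the symmetrical heptaenediyne may use up the mono-coupled product. The fallback builds the chain stepwise and unsymmetrically instead of using a symmetrical linchpin. It sets out from 12, 13 and 10: dialdehyde 13 is used in excess (2.5 equiv) in a single Wittig reaction with salt 12, and the C16 enynal 15 is now isolated. Sonogashira coupling of 15 with triflate 10 gives the ring B C25 aldehyde, (2E,4E,6E,8E,10E)-13-[(4R)-4-(tert-butyldimethylsilyloxy)-2,6,6-trimethylcyclohex-1-en-1-yl]-2,7,11-trimethyltrideca-2,4,6,8,10-pentaen-12-ynal F3. A second Wittig reaction of F3 with ylide 14 (from 12, NaOMe), followed by the same thermal isomerisation, comes back to the route at 17.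

**Further compounds**

F1 | step 11 | ring A C31 diol with free terminal alkyne, (1R,2S,4S)-4-(tert-butyldimethylsilyloxy)-2,6,6-trimethyl-1-[(3E,5E,7E,9E,11E,13E,15E)-3,7,12,16-tetramethyloctadeca-3,5,7,9,11,13,15-heptaene-1,17-diyn-1-yl]cyclohexane-1,2-diol | C#C/C(C)=C/C=C/C(C)=C/C=C/C=C(C)/C=C/C=C(C)/C#C[C@]1(O)C(C)(C)C[C@H](O[Si](C)(C)C(C)(C)C)C[C@]1(C)O
F2 | step 4 | trimethylsilyl enol ether of 8, tert-butyldimethyl{[(1R)-3,5,5-trimethyl-4-(trimethylsilyloxy)cyclohex-3-en-1-yl]oxy}silane | CC1=C(O[Si](C)(C)C)C(C)(C)C[C@H](O[Si](C)(C)C(C)(C)C)C1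
F3 | step 10 | ring B C25 aldehyde, (2E,4E,6E,8E,10E)-13-[(4R)-4-(tert-butyldimethylsilyloxy)-2,6,6-trimethylcyclohex-1-en-1-yl]-2,7,11-trimethyltrideca-2,4,6,8,10-pentaen-12-ynal | CC1=C(C#C/C(C)=C/C=C/C(C)=C/C=C/C=C(C)/C=O)C(C)(C)C[C@H](O[Si](C)(C)C(C)(C)C)C1
A1 | direct plan | common C15 enyne, tert-butyl (1R)-4-[(3E)-5-(tert-butyldimethylsilyloxy)-3-methylpent-3-en-1-yn-1-yl]-3,5,5-trimethylcyclohex-3-en-1-yl carbonate | CC1=C(C#C/C(C)=C/CO[Si](C)(C)C(C)(C)C)C(C)(C)C[C@H](OC(=O)OC(C)(C)C)C1
A2 | direct plan | anti-epoxide of A1 (3S,5R,6R; oxirane trans to O3) | CC(C)(C)[Si](C)(C)OC/C=C(C)/C#C[C@]12C(C)(C)C[C@H](OC(=O)OC(C)(C)C)C[C@@]1(C)O2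
A3 | direct plan | bridged cyclic carbonate, (1S,5S,8R)-8-[(3E)-5-(tert-butyldimethylsilyloxy)-3-methylpent-3-en-1-yn-1-yl]-8-hydroxy-1,7,7-trimethyl-2,4-dioxabicyclo[3.3.1]nonan-3-one | CC(C)(C)[Si](C)(C)OC/C=C(C)/C#C[C@]1(O)C(C)(C)C[C@H]2C[C@]1(C)OC(=O)O2
A4 | direct plan | ring A C15 aldehyde, (2E,4E)-3-methyl-5-[(1S,2S,4S)-1,2,4-trihydroxy-2,6,6-trimethylcyclohexyl]penta-2,4-dienal | O=C/C=C(C)/C=C/[C@]1(O)C(C)(C)C[C@H](O)C[C@]1(C)O
A5 | direct plan | ring B C25 Wittig salt, [(2E,4E,6E,8E,10E)-13-[(4R)-4-hydroxy-2,6,6-trimethylcyclohex-1-en-1-yl]-2,7,11-trimethyltrideca-2,4,6,8,10-pentaen-12-yn-1-yl]triphenylphosphonium bromide | CC1=C(C#C/C(C)=C/C=C/C(C)=C/C=C/C=C(C)/C[P+](c2ccccc2)(c2ccccc2)c2ccccc2)C(C)(C)C[C@H](O)C1.[Br-]
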